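**Plan**

- Numbering: C1 is the benzylic CH2, C2 the acetoxy stereocentre, C8 the ketone carbon. The retrosynthesis first takes a benzyl group off the phenol oxygen, then cuts C4–C5.
- The feature that allows this cut is the unbranched run of five methylenes C3–C7 between C2 and C8, well away from the benzene ring (the only ring, bought intact). Cutting it gives two primary alkyl fragments, each ending in a carboxyl group: (R)-4-acetoxy-5-arylpentanoic acid and 5-oxodecanoic acid.
- The acetoxy acid is an opened γ-lactone; its aryl–C1 bond is cut back to an aryl Grignard reagent and methyl (R)-4,5-epoxypentanoate, which comes from (R)-5-(hydroxymethyl)dihydrofuran-2(3H)-one.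
- The keto acid is cut at C8–C9 into glutaric anhydride and pentylmagnesium bromide.
- Forward, the chain is joined in the order aryl–C1 (step 4), C8–C9 (step 8), C4–C5 (step 10). No ring of the target is formed; a γ-lactone is closed in passing in step 4 and opened again in step 5.
- The only stereocentre, C2, is C5 of the purchased (R)-lactone; its C–O bond is never broken, and the phenol travels as a benzyl ether until the last step.

Key step: step 10

Assumption: lactone 1 is bought as the (R) enantiomer (D-glutamic acid series) in high enantiomeric purity, since no later step can raise it.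

**Route**

Step 1
Reactants: 1 (R)-5-(hydroxymethyl)dihydrofuran-2(3H)-one
Product: 2 [(2R)-5-oxotetrahydrofuran-2-yl]methyl 4-methylbenzenesulfonate
Conditions: TsCl, pyridine, CH2Cl2, 0 °C to rt
Reagents that add atoms: 4-methylbenzenesulfonyl chloride (TsCl), Cc1ccc(cc1)S(=O)(=O)Cl
Why: Sulfonylation of the primary alcohol with pyridine as base is routine for this lactone and leaves the stereocentre untouched.

Step 2
Reactants: 2 [(2R)-5-oxotetrahydrofuran-2-yl]methyl 4-methylbenzenesulfonate
Product: 4 methyl 3-[(2R)-oxiran-2-yl]propanoate, via ring-opened sodium alkoxide 3 (not isolated)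
Conditions: NaOMe (1.1 equiv), MeOH, 0 °C to rt
Reagents that add atoms: sodium methoxide (NaOMe), [Na+].[O-]C
Why: Methoxide opens the lactone by transesterification and the freed C4 alkoxide displaces the neighbouring primary tosylate (intramolecular Williamson reaction, 3-exo-tet), so the C–O bond at the stereocentre is kept and the (R) configuration is retained.

Step 3
Reactants: 5 3-bromo-5-methoxyphenol
Product: 6 1-(benzyloxy)-3-bromo-5-methoxybenzene
Conditions: BnBr, K2CO3, acetone, reflux
Reagents that add atoms: benzyl bromide, BrCc1ccccc1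
Why: Williamson O-benzylation masks the acidic phenol so that the aryl bromide can be converted into a Grignard reagent.

Step 4
Reactants: 6 1-(benzyloxy)-3-bromo-5-methoxybenzene; 4 methyl 3-[(2R)-oxiran-2-yl]propanoate
Product: 9 (R)-5-[3-(benzyloxy)-5-methoxybenzyl]dihydrofuran-2(3H)-one, via arylmagnesium bromide 7 (not isolated), via methyl hydroxy ester 8 (not isolated)
Conditions: Mg turnings, I2 (cat.), THF, 40 °C; then added slowly to 4, CuI (10 mol%), THF, −40 to −20 °C; 1 M HCl; TsOH·H2O (5 mol%), CH2Cl2, rt
Reagents that add atoms: none
Why: Copper-catalysed SN2 opening of the terminal epoxide by the aryl Grignard reagent should occur at the unsubstituted carbon much faster than addition to the methyl ester at −40 °C, and the γ-hydroxy ester then lactonises (5-exo-trig) under acid without involving the stereocentre.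

Step 5
Reactants: 9 (R)-5-[3-(benzyloxy)-5-methoxybenzyl]dihydrofuran-2(3H)-one
Product: 12 allyl (R)-4-acetoxy-5-[3-(benzyloxy)-5-methoxyphenyl]pentanoate, via potassium hydroxy carboxylate 10 (not isolated), via allyl hydroxy ester 11 (not isolated)
Conditions: KOH (1.05 equiv), THF/H2O, rt, then evaporation to dryness (toluene azeotrope); allyl bromide, DMF, rt; Ac2O, pyridine, DMAP (cat.), 0 °C to rt
Reagents that add atoms: potassium hydroxide (KOH), [K+].[OH-]; allyl bromide, C=CCBr; acetic anhydride, CC(=O)OC(C)=O
Why: Saponification of the γ-lactone, SN2 O-alkylation of the dry potassium carboxylate and immediate DMAP-catalysed acetylation should trap the open-chain form before it can relactonise, with C4 unchanged.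

Step 6
Reactants: 12 allyl (R)-4-acetoxy-5-[3-(benzyloxy)-5-methoxyphenyl]pentanoate
Product: 13 (R)-4-acetoxy-5-[3-(benzyloxy)-5-methoxyphenyl]pentanoic acid
Conditions: Pd(PPh3)4 (3 mol%), morpholine (3 equiv), THF, rt; cold 1 M HCl wash
Reagents that add atoms: none
Why: Zerovalent palladium ionises the allyl ester to a π-allyl complex that morpholine captures (Tsuji–Trost deallylation), leaving the secondary acetate and the benzyl ether intact.

Step 7
Reactants: 13 (R)-4-acetoxy-5-[3-(benzyloxy)-5-methoxyphenyl]pentanoic acid
Product: 14 1,3-dioxoisoindolin-2-yl (R)-4-acetoxy-5-[3-(benzyloxy)-5-methoxyphenyl]pentanoate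
Conditions: N-hydroxyphthalimide (1.1 equiv), N,N'-diisopropylcarbodiimide (1.1 equiv), DMAP (5 mol%), CH2Cl2, rt
Reagents that add atoms: N-hydroxyphthalimide, ON1C(=O)c2ccccc2C1=O
Why: Steglich-type carbodiimide esterification gives the redox-active ester under neutral conditions that do not disturb the acetate or the stereocentre.

Step 8
Reactants: 15 glutaric anhydride; 16 pentylmagnesium bromide
Product: 17 5-oxodecanoic acid
Conditions: 16 (1.0 equiv) added slowly to 15 (1.2 equiv), THF, −78 °C; 1 M HCl
Reagents that add atoms: none
Why: Acylation of the Grignard reagent by the cyclic anhydride at low temperature should stop at the ketone, because the anhydride is kept in excess by inverse addition and the product is held as a magnesium carboxylate.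

Step 9
Reactants: 17 5-oxodecanoic acid
Product: 18 1,3-dioxoisoindolin-2-yl 5-oxodecanoate
Conditions: N-hydroxyphthalimide (1.1 equiv), N,N'-diisopropylcarbodiimide (1.1 equiv), DMAP (5 mol%), CH2Cl2, rt
Reagents that add atoms: N-hydroxyphthalimide, ON1C(=O)c2ccccc2C1=O
Why: The same Steglich-type esterification activates the keto acid, and the ketone does not interfere.

Step 10
Reactants: 14 1,3-dioxoisoindolin-2-yl (R)-4-acetoxy-5-[3-(benzyloxy)-5-methoxyphenyl]pentanoate; 18 1,3-dioxoisoindolin-2-yl 5-oxodecanoate
Product: 19 (R)-1-[3-(benzyloxy)-5-methoxyphenyl]-8-oxotridecan-2-yl acetate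
Conditions: 14 (1 equiv), 18 (3 equiv), NiCl2·glyme (20 mol%), 2,2':6',2''-terpyridine (20 mol%), NaI, DMF, undivided cell, Zn anode, reticulated vitreous carbon cathode, constant current, rt; dilute HCl work-up
Reagents that add atoms: none
Why: Low-valent nickel–terpyridine formed at the cathode passes one electron to each N-acyloxyphthalimide, which fragments to phthalimide anion, CO2 and a primary alkyl radical; one radical is held as an alkylnickel species, this captures the second radical, and reductive elimination from trivalent nickel forms the C4–C5 bond, with the zinc anode as terminal reductant. The closest known reaction type is the nickel-electrocatalytic doubly decarboxylative C(sp3)–C(sp3) coupling of two redox-active esters of aliphatic acids, a class that accepts primary partners bearing esters, ethers and ketones. No ring closes and no stereocentre is created; C2 sits two carbons from the radical site, none of its bonds is broken, and the (R) configuration is carried through. The selectivity needed is cross- over homo-coupling, which two similar primary radicals do not supply, so the inexpensive keto ester 18 is used in threefold excess to push the statistics toward 19. The conditions are reductive, so the electron-rich dialkoxyarene is not oxidised as it would be at a Kolbe anode, and neither radical has an acyloxy or other leaving group on the adjacent carbon, so acyloxy shift and β-elimination are not expected.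

Step 11
Reactants: 19 (R)-1-[3-(benzyloxy)-5-methoxyphenyl]-8-oxotridecan-2-yl acetate
Product: 20 (R)-1-(3-hydroxy-5-methoxyphenyl)-8-oxotridecan-2-yl acetate
Conditions: H2 (1 atm), 10% Pd/C, EtOAc, rt
Reagents that add atoms: none
Why: Hydrogenolysis of the aryl benzyl ether over Pd/C is selective beside an aliphatic ketone and a non-benzylic secondary acetate, so it should free the phenol and give the target.

**Compound list**

1 | (R)-5-(hydroxymethyl)dihydrofuran-2(3H)-one | O=C1CC[C@H](CO)O1 | starting material
2 | [(2R)-5-oxotetrahydrofuran-2-yl]methyl 4-methylbenzenesulfonate | O=C1CC[C@H](COS(=O)(=O)c2ccc(C)cc2)O1 | intermediate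
3 | sodium alkoxide of methyl (R)-4-hydroxy-5-(tosyloxy)pentanoate (formed in the flask) | COC(=O)CC[C@@H]([O-])COS(=O)(=O)c1ccc(C)cc1.[Na+] | intermediate
4 | methyl 3-[(2R)-oxiran-2-yl]propanoate (methyl (R)-4,5-epoxypentanoate) | COC(=O)CC[C@@H]1CO1 | intermediate
5 | 3-bromo-5-methoxyphenol | COc1cc(O)cc(Br)c1 | starting material
6 | 1-(benzyloxy)-3-bromo-5-methoxybenzene | COc1cc(Br)cc(OCc2ccccc2)c1 | intermediate
7 | [3-(benzyloxy)-5-methoxyphenyl]magnesium bromide (formed in the flask) | COc1cc([Mg]Br)cc(OCc2ccccc2)c1 | intermediate
8 | methyl (R)-5-[3-(benzyloxy)-5-methoxyphenyl]-4-hydroxypentanoate (formed in the flask, first as its bromomagnesium alkoxide) | COC(=O)CC[C@@H](O)Cc1cc(OC)cc(OCc2ccccc2)c1 | intermediate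
9 | (R)-5-[3-(benzyloxy)-5-methoxybenzyl]dihydrofuran-2(3H)-one | O=C1CC[C@H](Cc2cc(OC)cc(OCc3ccccc3)c2)O1 | intermediate
10 | potassium (R)-5-[3-(benzyloxy)-5-methoxyphenyl]-4-hydroxypentanoate (formed in the flask) | [K+].[O-]C(=O)CC[C@@H](O)Cc1cc(OC)cc(OCc2ccccc2)c1 | intermediate
11 | allyl (R)-5-[3-(benzyloxy)-5-methoxyphenyl]-4-hydroxypentanoate (formed in the flask) | C=CCOC(=O)CC[C@@H](O)Cc1cc(OC)cc(OCc2ccccc2)c1 | intermediate
12 | allyl (R)-4-acetoxy-5-[3-(benzyloxy)-5-methoxyphenyl]pentanoate | C=CCOC(=O)CC[C@H](Cc1cc(OC)cc(OCc2ccccc2)c1)OC(C)=O | intermediate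
13 | (R)-4-acetoxy-5-[3-(benzyloxy)-5-methoxyphenyl]pentanoic acid | OC(=O)CC[C@H](Cc1cc(OC)cc(OCc2ccccc2)c1)OC(C)=O | intermediate
14 | 1,3-dioxoisoindolin-2-yl (R)-4-acetoxy-5-[3-(benzyloxy)-5-methoxyphenyl]pentanoate | O=C(CC[C@H](Cc1cc(OC)cc(OCc2ccccc2)c1)OC(C)=O)ON1C(=O)c2ccccc2C1=O | intermediate
15 | glutaric anhydride | O=C1CCCC(=O)O1 | starting material
16 | pentylmagnesium bromide | CCCCC[Mg]Br | starting material
17 | 5-oxodecanoic acid | CCCCCC(=O)CCCC(=O)O | intermediate
18 | 1,3-dioxoisoindolin-2-yl 5-oxodecanoate | CCCCCC(=O)CCCC(=O)ON1C(=O)c2ccccc2C1=O | intermediate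
19 | (R)-1-[3-(benzyloxy)-5-methoxyphenyl]-8-oxotridecan-2-yl acetate | CCCCCC(=O)CCCCC[C@H](Cc1cc(OC)cc(OCc2ccccc2)c1)OC(C)=O | intermediate
20 | (R)-1-(3-hydroxy-5-methoxyphenyl)-8-oxotridecan-2-yl acetate (CNP0302149.1) | CCCCCC(=O)CCCCC[C@H](Cc1cc(O)cc(OC)c1)OC(C)=O | target

**Step count and risks**

Total step count: 11.
Longest linear sequence: 8 steps (steps 1, 2, 4, 5, 6, 7, 10 and 11, from lactone 1).

Steps most likely to fail:

Step 10. Statistical homo-coupling may consume the limiting ester 14, and premature reduction of either radical (hydrodecarboxylation) or a 1,5-hydrogen shift in the keto radical may erode the cross-coupled product. The fallback keeps the carboxyl carbon as C5 and makes the C5–C6 bond instead. It sets out from acid 13: BH3·SMe2 in THF (0 °C to rt) should reduce the acid selectively beside the acetate to (R)-1-[3-(benzyloxy)-5-methoxyphenyl]-5-hydroxypentan-2-yl acetate F1. I2, PPh3 and imidazole (CH2Cl2, 0 °C) then give (R)-1-[3-(benzyloxy)-5-methoxyphenyl]-5-iodopentan-2-yl acetate F2. A Giese addition of the derived primary radical to commercial oct-1-en-3-one ((Me3Si)3SiH, AIBN, toluene, 80 °C, excess enone) comes back to the route at 19.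

Step 4. The Grignard reagent may add to the methyl ester in competition with epoxide opening, and magnesium bromide may open the epoxide to a bromohydrin. The fallback skips the epoxy ester and uses a stoichiometric Gilman cuprate on the lactone tosylate, a displacement known for this tosylate with dialkylcuprates. It sets out from bromide 6 and tosylate 2: bromine–lithium exchange (n-BuLi, THF, −78 °C) gives [3-(benzyloxy)-5-methoxyphenyl]lithium F3. CuI (0.5 equiv) converts it into lithium bis[3-(benzyloxy)-5-methoxyphenyl]cuprate F4, which should displace the primary tosylate of 2 (THF, −40 to 0 °C; aqueous NH4Cl work-up) and comes back to the route at lactone 9.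

Step 8. A second addition of the Grignard reagent to the newly formed ketone may compete with the first acylation. The fallback goes through a Weinreb amide and sets out from anhydride 15: N,O-dimethylhydroxylamine hydrochloride and pyridine (CH2Cl2, rt) open it to 5-[methoxy(methyl)amino]-5-oxopentanoic acid F5. Pentylmagnesium bromide 16 (2.2 equiv, THF, −78 to 0 °C) first deprotonates the acid and then adds once to the amide, whose chelated adduct collapses only on acidic work-up; this comes back to the route at 17.

**Further compounds**

F1 | step 10 | (R)-1-[3-(benzyloxy)-5-methoxyphenyl]-5-hydroxypentan-2-yl acetate | OCCC[C@H](Cc1cc(OC)cc(OCc2ccccc2)c1)OC(C)=O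
F2 | step 10 | (R)-1-[3-(benzyloxy)-5-methoxyphenyl]-5-iodopentan-2-yl acetate | ICCC[C@H](Cc1cc(OC)cc(OCc2ccccc2)c1)OC(C)=O
F3 | step 4 | [3-(benzyloxy)-5-methoxyphenyl]lithium | [Li]c1cc(OC)cc(OCc2ccccc2)c1
F4 | step 4 | lithium bis[3-(benzyloxy)-5-methoxyphenyl]cuprate | [Li+].COc1cc([Cu-]c2cc(OC)cc(OCc3ccccc3)c2)cc(OCc2ccccc2)c1
F5 | step 8 | 5-[methoxy(methyl)amino]-5-oxopentanoic acid | CON(C)C(=O)CCCC(=O)O
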